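The quinone ring (C1=O between C2–OMe and the chain-bearing C6; C3–H; C4=O; C5–H) is read as an oxidised 3-methoxy-5-alkylphenol, since O at C4 and OMe at C2 sit meta across C3–H. That phenol is built in one operation from an acyclic diazo ketone carrying the (R)-acetoxy chain and methoxyacetylene: photochemical Wolff shift to a vinylketene, [2+2] with the ynol ether, 4π opening and 6π closure create the C1–C2 and C4–C5 bonds (with C3–C4 and C1–C6). In the precursor C4 is an acyl carbon bonded to C6 and C1, so the skeleton is reorganised. The stereocentre comes from (R)-epichlorohydrin; the C1 carbonyl is added last by phenol oxidation.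

Key step: step 6

Assumption: compounds 1, 2, 5 and 13 are bought; methoxyacetylene is volatile and is therefore made fresh in step 5.

Step 1
Reactants: 1 (R)-epichlorohydrin; 2 decylmagnesium bromide
Product: 4 (R)-1,2-epoxytridecane, via (R)-1-chlorotridecan-2-ol 3 (not isolated)
Conditions: CuI (10 mol %), THF, −40 → 0 °C; then 2 M aq. NaOH, MeOH, rt
Reagents that add atoms: none
Why: Copper-catalysed Grignard opening of the epoxide at its CH2 terminus (SN2) followed by Williamson-type closure of the chlorohydrin; the C–O stereocentre of 1 is never broken, so (R) is carried into 4.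

Step 2
Reactants: 4 (R)-1,2-epoxytridecane; 5 acetone N,N-dimethylhydrazone
Product: 8 (R)-2-oxohexadecan-5-yl acetate, via hydrazone lithium alkoxide 6 (not isolated), via acetoxy hydrazone 7 (not isolated)
Conditions: 5, n-BuLi, THF, −78 → 0 °C; 4, 0 °C → rt; Ac2O, 0 °C → rt; then sat. aq. oxalic acid/Et2O, rt
Reagents that add atoms: acetic anhydride CC(=O)OC(C)=O; water O
Why: Aza-enolate (hydrazone) alkylation in which the lithiated hydrazone attacks the unsubstituted epoxide carbon (SN2), the alkoxide is acetylated in the flask and two-phase acid hydrolysis should free the methyl ketone without touching the acetate or the stereocentre.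

Step 3
Reactants: 8 (R)-2-oxohexadecan-5-yl acetate
Product: 10 (R)-3-methylidene-2-oxohexadecan-5-yl acetate, via anilino Mannich base 9 (not isolated)
Conditions: (CH2O)n (3 equiv), N-methylanilinium trifluoroacetate, THF, reflux
Reagents that add atoms: paraformaldehyde (as formaldehyde) C=O
Why: Mannich condensation–elimination (α-methylenation) in which acid-catalysed enolisation favours the more substituted α-carbon C3, so the methylene should be placed between the carbonyl and the chain and the β-amino ketone 9 eliminates under the same conditions.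

Step 4
Reactants: 10 (R)-3-methylidene-2-oxohexadecan-5-yl acetate
Product: 12 (R)-1-diazo-3-methylidene-2-oxohexadecan-5-yl acetate, via trifluoroacetyl ketone 11 (not isolated)
Conditions: LiN(SiMe3)2, THF, −78 °C (inverse addition); CF3CO2CH2CF3, −78 °C; then MsN3, Et3N, H2O (1 equiv), MeCN, rt
Reagents that add atoms: methanesulfonyl azide CS(=O)(=O)N=[N+]=[N-]
Why: Deacylative (detrifluoroacetylative) Regitz diazo transfer, in which kinetic enolisation is possible only at the methyl group and the trifluoroacetyl activator is lost during the transfer; acylation of diazomethane is avoided because it would compete with dipolar cycloaddition to the acrylic C=C.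

Step 5
Reactants: 13 chloroacetaldehyde dimethyl acetal
Product: 15 methoxyacetylene, via sodium methoxyethynide 14 (not isolated)
Conditions: NaNH2 (3 equiv), liq. NH3, −33 °C; then cold sat. aq. NaCl; distilled into ClCH2CH2Cl at −78 °C
Reagents that add atoms: none
Why: Double β-elimination (loss of methanol, then of HCl) with excess NaNH2 gives the sodium acetylide, which is protonated on aqueous quench, the standard preparation of a 1-alkoxyalkyne.

Step 6
Reactants: 12 (R)-1-diazo-3-methylidene-2-oxohexadecan-5-yl acetate; 15 methoxyacetylene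
Product: 20 (R)-1-(3-hydroxy-5-methoxyphenyl)tridecan-2-yl acetate, via vinylketene 16 (not isolated), via methoxycyclobutenone 17 (not isolated), via dienylketene 18 (not isolated), via cyclohexadienone 19 (not isolated)
Conditions: 15 (3 equiv), ClCH2CH2Cl (0.1 M), hν 254 nm (low-pressure Hg, quartz), 10–15 °C; then sealed tube, 80 °C
Reagents that add atoms: none
Why: Light expels N2 from 12 and the alkenyl group migrates from the acyl carbon to the carbene carbon (Wolff rearrangement) to give vinylketene 16; the nucleophilic CH terminus of 15 attacks the ketene carbonyl carbon, the [2+2] adduct 17 opens (4π) to dienylketene 18, and 18 closes through its terminal CH2 onto the ketene carbon and tautomerises to the phenol. The closest known reaction type is the Danheiser benzannulation in its diazo ketone (photo-Wolff) variant with an alkoxyacetylene as ketenophile. The transient four-membered ring closes by ketene–alkyne [2+2] cycloaddition and the six-membered ring by thermal disrotatory 6π-electrocyclisation of the dienylketene isomer that has the ketene and the alkene on the same side; ring opening of 17 is reversible, so the unproductive isomer should funnel back. No stereocentre is created, since the sp3 ring carbon of 17 is lost on ring opening and the remote (R) acetoxy carbinol takes no part. The step needs one regiochemistry, OMe meta to OH, and the polarisation of the ynol ether (β-carbon nucleophilic) against the electrophilic ketene carbonyl carbon secures it. Excess alkyne and dilution are meant to keep 16 from acylating the phenol as it forms.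

Step 7
Reactants: 20 (R)-1-(3-hydroxy-5-methoxyphenyl)tridecan-2-yl acetate
Product: 21 (R)-1-(5-methoxy-3,6-dioxocyclohexa-1,4-dien-1-yl)tridecan-2-yl acetate (target)
Conditions: K2[ON(SO3)2] (2.5 equiv), aq. KH2PO4 buffer, acetone/H2O, 0 °C → rt
Reagents that add atoms: potassium nitrosodisulfonate [K+].[K+].[O]N(S(=O)(=O)[O-])S(=O)(=O)[O-]
Why: Teuber oxidation, in which the phenoxyl radical couples with a second nitroxide at the only para carbon (between OMe and the alkyl group) and the adduct collapses to the para-quinone, while the acetate and the stereocentre are inert to the buffered medium.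

Compound list
1 | (R)-epichlorohydrin [(2R)-2-(chloromethyl)oxirane] | ClC[C@H]1CO1 | starting material
2 | decylmagnesium bromide | CCCCCCCCCC[Mg]Br | starting material
3 | (R)-1-chlorotridecan-2-ol (present as its magnesium alkoxide) | CCCCCCCCCCC[C@@H](O)CCl | intermediate (not isolated)
4 | (R)-1,2-epoxytridecane [(2R)-2-undecyloxirane] | CCCCCCCCCCC[C@@H]1CO1 | intermediate
5 | acetone N,N-dimethylhydrazone | CC(C)=NN(C)C | starting material
6 | lithium (5R)-2-(dimethylhydrazinylidene)hexadecan-5-olate | CCCCCCCCCCC[C@H](CCC(C)=NN(C)C)[O-].[Li+] | intermediate (not isolated)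
7 | (5R)-2-(dimethylhydrazinylidene)hexadecan-5-yl acetate | CCCCCCCCCCC[C@H](CCC(C)=NN(C)C)OC(C)=O | intermediate (not isolated)
8 | (R)-2-oxohexadecan-5-yl acetate | CCCCCCCCCCC[C@H](CCC(C)=O)OC(C)=O | intermediate
9 | (5R)-3-[(N-methylanilino)methyl]-2-oxohexadecan-5-yl acetate (both C3 epimers) | CCCCCCCCCCC[C@H](CC(CN(C)c1ccccc1)C(C)=O)OC(C)=O | intermediate (not isolated)
10 | (R)-3-methylidene-2-oxohexadecan-5-yl acetate | CCCCCCCCCCC[C@H](CC(=C)C(C)=O)OC(C)=O | intermediate
11 | (7R)-1,1,1-trifluoro-5-methylidene-2,4-dioxooctadecan-7-yl acetate | CCCCCCCCCCC[C@H](CC(=C)C(=O)CC(=O)C(F)(F)F)OC(C)=O | intermediate (not isolated)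
12 | (R)-1-diazo-3-methylidene-2-oxohexadecan-5-yl acetate | CCCCCCCCCCC[C@H](CC(=C)C(=O)C=[N+]=[N-])OC(C)=O | intermediate
13 | chloroacetaldehyde dimethyl acetal (2-chloro-1,1-dimethoxyethane) | COC(CCl)OC | starting material
14 | sodium methoxyethynide | [Na+].[C-]#COC | intermediate (not isolated)
15 | methoxyacetylene (methoxyethyne) | COC#C | intermediate
16 | (5R)-3-methylidene-1-oxohexadec-1-en-5-yl acetate (vinylketene) | CCCCCCCCCCC[C@H](CC(=C)C=C=O)OC(C)=O | intermediate (not isolated)
17 | (4R)-2-(2-methoxy-4-oxocyclobut-2-en-1-yl)pentadec-1-en-4-yl acetate (both epimers at the ring CH) | CCCCCCCCCCC[C@H](CC(=C)C1C(=O)C=C1OC)OC(C)=O | intermediate (not isolated)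
18 | (3E,7R)-3-methoxy-5-methylidene-1-oxooctadeca-1,3-dien-7-yl acetate (dienylketene) | CCCCCCCCCCC[C@H](CC(=C)/C=C(OC)\C=C=O)OC(C)=O | intermediate (not isolated)
19 | (2R)-1-(3-methoxy-5-oxocyclohexa-1,3-dien-1-yl)tridecan-2-yl acetate | CCCCCCCCCCC[C@H](CC1=CC(OC)=CC(=O)C1)OC(C)=O | intermediate (not isolated)
20 | (R)-1-(3-hydroxy-5-methoxyphenyl)tridecan-2-yl acetate | CCCCCCCCCCC[C@H](Cc1cc(O)cc(OC)c1)OC(C)=O | intermediate
21 | (R)-1-(5-methoxy-3,6-dioxocyclohexa-1,4-dien-1-yl)tridecan-2-yl acetate | CCCCCCCCCCC[C@H](CC1=CC(=O)C=C(OC)C1=O)OC(C)=O | target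

Total step count: 7. Longest linear sequence: 6 (steps 1, 2, 3, 4, 6, 7); step 5 is a one-step side branch.

Steps most likely to fail

Step 6 (key step). What may go wrong: the photochemical Wolff shift has to compete with light absorption by the phenol as it accumulates and with acylation of that phenol by vinylketene 16, and the volatile ynol ether may escape from solution so that 16 oligomerises before the [2+2] capture. Fallback (same vinylketene, made without a diazo compound and without light): setting out from epoxide 4, CH2=C(CH3)MgBr with catalytic CuI in THF at −30 °C should open the epoxide at CH2 to give (R)-2-methylpentadec-1-en-4-ol F1. n-BuLi (2.2 equiv)/TMEDA in hexane metalates the alkoxide at the allylic methyl group, and CO2 should give dilithium (R)-5-oxido-3-methylidenehexadecanoate F2. This is acetylated in the same flask with Ac2O and should give, after aqueous work-up, (R)-5-acetoxy-3-methylidenehexadecanoic acid F3. (COCl)2 with catalytic DMF in CH2Cl2 gives (R)-5-acetoxy-3-methylidenehexadecanoyl chloride F4. Slow addition of Et3N to F4 and 15 (3 equiv) in CH2Cl2 at 0 °C removes HCl across the acyl carbon and its α-CH2 and should regenerate vinylketene 16, where the fallback is back on the route (16 → 17 at room temperature, then 80 °C → 20). In F4 the acyl carbon (future C4) is bonded to the future C1 and not to C5, so the ring is assembled by the same bond formations.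

Step 4. What may go wrong: the kinetic lithium enolate of 10 may add to the exo-methylene enone of a second molecule (oligomerisation) faster than it is trifluoroacetylated. Fallback (diazo transfer before the enone exists): setting out from ketone 8, Me3SiCl/NaI/Et3N in MeCN should give the more substituted silyl enol ether (2Z,5R)-2-(trimethylsilyloxy)hexadec-2-en-5-yl acetate F5. N,N-Dimethylmethyleneiminium iodide in CH2Cl2 converts it into the Mannich base (5R)-3-[(dimethylamino)methyl]-2-oxohexadecan-5-yl acetate F6. LiN(SiMe3)2/CF3CO2CH2CF3 at −78 °C acylates the methyl group to give (7R)-5-[(dimethylamino)methyl]-1,1,1-trifluoro-2,4-dioxooctadecan-7-yl acetate F7, with no Michael acceptor present, and MsN3/Et3N/H2O in MeCN should give (5R)-1-diazo-3-[(dimethylamino)methyl]-2-oxohexadecan-5-yl acetate F8. MeI quaternises the amine to the trimethylammonium iodide F9, and NaHCO3 in CH2Cl2/H2O eliminates trimethylamine to give 12.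

Step 3. What may go wrong: methylene transfer at the methyl group or twice, and acid-promoted oligomerisation of the enone during the reflux. Fallback (methylene placed through a carboxyl-activated carbon): setting out from epoxide 4, methyl acetoacetate/NaOMe in MeOH at reflux should open the epoxide and lactonise to (5R)-3-acetyl-5-undecyloxolan-2-one F10. NaOH (1 equiv) in H2O/THF at 0 °C opens the lactone to sodium (4R)-2-acetyl-4-hydroxypentadecanoate F11. Aqueous CH2O with Et2NH·HCl then effects a Mannich reaction at the doubly activated carbon and decarboxylative elimination to (R)-5-hydroxy-3-methylidenehexadecan-2-one F12. Ac2O/pyridine/DMAP acetylates F12 to give 10.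

Further compounds
F1 | step 6 | (R)-2-methylpentadec-1-en-4-ol | CCCCCCCCCCC[C@H](CC(C)=C)O
F2 | step 6 | dilithium (R)-5-oxido-3-methylidenehexadecanoate | CCCCCCCCCCC[C@H](CC(=C)CC(=O)[O-])[O-].[Li+].[Li+]
F3 | step 6 | (R)-5-acetoxy-3-methylidenehexadecanoic acid | CCCCCCCCCCC[C@H](CC(=C)CC(=O)O)OC(C)=O
F4 | step 6 | (R)-5-acetoxy-3-methylidenehexadecanoyl chloride | CCCCCCCCCCC[C@H](CC(=C)CC(Cl)=O)OC(C)=O
F5 | step 4 | (2Z,5R)-2-(trimethylsilyloxy)hexadec-2-en-5-yl acetate | CCCCCCCCCCC[C@H](C/C=C(/C)O[Si](C)(C)C)OC(C)=O
F6 | step 4 | (5R)-3-[(dimethylamino)methyl]-2-oxohexadecan-5-yl acetate | CCCCCCCCCCC[C@H](CC(CN(C)C)C(C)=O)OC(C)=O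
F7 | step 4 | (7R)-5-[(dimethylamino)methyl]-1,1,1-trifluoro-2,4-dioxooctadecan-7-yl acetate | CCCCCCCCCCC[C@H](CC(CN(C)C)C(=O)CC(=O)C(F)(F)F)OC(C)=O
F8 | step 4 | (5R)-1-diazo-3-[(dimethylamino)methyl]-2-oxohexadecan-5-yl acetate | CCCCCCCCCCC[C@H](CC(CN(C)C)C(=O)C=[N+]=[N-])OC(C)=O
F9 | step 4 | [(4R)-4-acetoxy-2-(diazoacetyl)pentadecyl]trimethylammonium iodide | CCCCCCCCCCC[C@H](CC(C[N+](C)(C)C)C(=O)C=[N+]=[N-])OC(C)=O.[I-]
F10 | step 3 | (5R)-3-acetyl-5-undecyloxolan-2-one | CCCCCCCCCCC[C@@H]1CC(C(C)=O)C(=O)O1
F11 | step 3 | sodium (4R)-2-acetyl-4-hydroxypentadecanoate | CCCCCCCCCCC[C@H](CC(C(C)=O)C(=O)[O-])O.[Na+]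
F12 | step 3 | (R)-5-hydroxy-3-methylidenehexadecan-2-one | CCCCCCCCCCC[C@H](CC(=C)C(C)=O)O
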